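Everything rests on disconnecting the two carbon arms of the quaternary spiro carbon C1, the atom common to the cyclohexene, tetrahydrofuran and oxetane rings. The acetal carbon and the tetrahydrofuran CH2 are 1,3-related, so a cyclopropane spiro-fused at C1 can hold both. One asymmetric copper-carbene [2+1] addition of ethyl diazoacetate to an exocyclic silyl dienol ether forms the C1–CH2 bond, sets C1 and stores the aldehyde as a siloxycyclopropane; fluoride-triggered retro-aldol opening then releases it. The precursor is a 2,6,6-trimethylcyclohex-2-enylidene silyl enol ether whose C5, next to the gem-dimethyl carbon, carries a dioxolane, the future vinyl bromide site.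

Key step: step 7

Remark 1 (locants): ring A is numbered C1 (quaternary spiro carbon), C2 (methyl-bearing), C3, C4, C5, C6 (gem-dimethyl carbon); Cα is the carbinol carbon, Cβ the tetrahydrofuran CH2, Cac the acetal carbon.
Remark 2 (precursor design): the vinylic bromine of the target sits on C5, between C4 and C6, so ring A must carry its latent carbonyl there; ring A is therefore built from a 2,2-dimethyl-1,3-dione.
Remark 3 (ligand): the ligand enantiomer in step 7 is the one that gives the drawn configuration at C1; the sense of induction is to be checked on 14.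

Step 1
Reactants: 1 2,2-dimethylcyclohexane-1,3-dione; 2 ethylene glycol
Product: 3 6,6-dimethyl-1,4-dioxaspiro[4.5]decan-7-one
Conditions: 2 (1.1 equiv), TsOH·H2O (cat.), PhH, reflux, Dean–Stark
Reagents that add atoms: none
Why: Acid-catalysed ketalisation with azeotropic removal of water; the symmetrical dione stops at the monoketal because a second dioxolane next to the same quaternary carbon is sterically disfavoured.

Step 2
Reactants: 3 6,6-dimethyl-1,4-dioxaspiro[4.5]decan-7-one
Product: 4 (±)-6,6,8-trimethyl-1,4-dioxaspiro[4.5]decan-7-one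
Conditions: LiN(i-Pr)2, THF, −78 °C; MeI, −78 → 0 °C
Reagents that add atoms: iodomethane, CI
Why: Enolate alkylation: the single enolisable α-methylene gives one kinetic lithium enolate, which is methylated by SN2 attack on iodomethane; the new stereocentre is racemic and vanishes in step 3.

Step 3
Reactants: 4 (±)-6,6,8-trimethyl-1,4-dioxaspiro[4.5]decan-7-one
Product: 6 6,6,8-trimethyl-1,4-dioxaspiro[4.5]dec-8-en-7-one, via trimethylsilyl enol ether 5 (not isolated)
Conditions: LiN(i-Pr)2, Me3SiCl, THF, −78 → 0 °C; then Pd(OAc)2 (1.0 equiv), MeCN, rt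
Reagents that add atoms: none
Why: Saegusa–Ito oxidation: the only possible silyl enol ether 5 transfers its enolate to divalent palladium, and β-hydride elimination toward the ring CH2 gives the endocyclic 2-methyl enone, as established for enol ethers of 2-methylcyclohexanones.

Step 4
Reactants: 6 6,6,8-trimethyl-1,4-dioxaspiro[4.5]dec-8-en-7-one; 7 trimethylsulfonium iodide
Product: 8 (±)-4,8,8-trimethyl-1-oxaspiro[2.5]oct-4-en-7-one 7-(ethylene ketal) (oxirane spiro at C1 of ring A)
Conditions: 7, KOt-Bu, DMSO/THF, 0 °C → rt
Reagents that add atoms: none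
Why: Corey–Chaykovsky epoxidation: dimethylsulfonium methylide made in the flask adds to the carbonyl carbon (sulfonium ylides add 1,2 to enones) and the betaine closes to the oxirane with loss of dimethyl sulfide; the spiro stereocentre is racemic and is erased in step 6.

Step 5
Reactants: 8 (±)-4,8,8-trimethyl-1-oxaspiro[2.5]oct-4-en-7-one 7-(ethylene ketal)
Product: 9 (±)-6,6,8-trimethyl-1,4-dioxaspiro[4.5]dec-8-ene-7-carbaldehyde
Conditions: MgBr2·OEt2 (0.3 equiv), Et2O, 0 °C
Reagents that add atoms: none
Why: Meinwald rearrangement: the Lewis acid opens the oxirane at its tertiary, allylic carbon and a 1,2-hydride shift from the CH2O carbon gives the β,γ-unsaturated aldehyde, whose racemic C1 centre becomes sp2 in step 6.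

Step 6
Reactants: 9 (±)-6,6,8-trimethyl-1,4-dioxaspiro[4.5]dec-8-ene-7-carbaldehyde
Product: 10 (E)-tert-butyldimethyl[(6,6,8-trimethyl-1,4-dioxaspiro[4.5]dec-8-en-7-ylidene)methoxy]silane (ring A silyl dienol ether, C5 dioxolane; siloxy group on the side of C2)
Conditions: TBSOTf, Et3N, CH2Cl2, −78 → 0 °C
Reagents that add atoms: tert-butyldimethylsilyl trifluoromethanesulfonate, CC(C)(C)[Si](C)(C)OS(=O)(=O)C(F)(F)F
Why: Soft enolisation with O-silylation: the one α-hydrogen of 9, on C1 and allylic, is removed by the amine after silylation of the carbonyl oxygen, which gives the conjugated dienol ether, drawn as the (E) isomer, its geometry affecting only a cyclopropane centre that is erased in step 8.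

Step 7
Reactants: 10 (E)-silyl dienol ether; 11 ethyl diazoacetate
Product: 12 ethyl (1R,2R,3R)-2-(tert-butyldimethylsilyloxy)-4,8,8-trimethyl-7-oxospiro[2.5]oct-4-ene-1-carboxylate 7-(ethylene ketal) (spiro siloxycyclopropane ester; C1 of ring A is the spiro carbon; configuration of the two CH carbons of no consequence)
Conditions: (CuOTf)2·C6H6 (2 mol %), the appropriate enantiomer of t-Bu-box [2,2'-(propane-2,2-diyl)bis(4-tert-butyl-4,5-dihydrooxazole)] (4.4 mol %), CH2Cl2, 0 °C → rt, 11 (2 equiv) by syringe pump over 8 h
Reagents that add atoms: none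
Why: Monovalent copper decomposes 11 to a copper carbene, whose electrophilic carbon is attacked by C1, the nucleophilic terminus of the enol ether, while positive charge builds up on the siloxy-bearing carbon and the second bond closes there in a concerted, asynchronous [2+1] addition. The closest known reaction type is the copper bis(oxazoline)-catalysed asymmetric cyclopropanation of silyl enol ethers with diazoacetates to 2-siloxycyclopropanecarboxylates, which is also known for enol ethers of α-branched aldehydes that give spiro products. The spiro cyclopropane, the only ring closed, forms by this [2+1] carbene addition across the exocyclic C1=CH bond. The ester-bearing carbon is set by the ligand, which decides the face of the carbene that the alkene reaches; C1 is set by the same event together with the preference of the ester for the side of flat C2 over the gem-dimethyl carbon C6; the siloxy carbon follows stereospecifically from the enol ether geometry, and only C1 outlives step 8. The step needs chemoselectivity for the exocyclic alkene over the ring alkene C2=C3 and one sense of alkene orientation: the siloxy group makes C1=CH the most electron-rich π bond, C2=C3 is trisubstituted with C2 wedged between C1 and its methyl group, and the bulk of C6 fixes the orientation. Slow addition of 11 suppresses carbene dimerisation.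

Step 8
Reactants: 12 spiro siloxycyclopropane ester
Product: 14 ethyl 2-[(1R)-1-formyl-2,6,6-trimethyl-5-oxocyclohex-2-en-1-yl]acetate, via ketal oxo ester 13 (not isolated)
Conditions: TBAF, AcOH, THF, 0 °C; then 1 M HCl, rt
Reagents that add atoms: water, O
Why: Fluoride-induced retro-aldol ring opening of a 2-siloxycyclopropanecarboxylate: desilylation gives a cyclopropanolate that cleaves the bond between the oxygen-bearing carbon and the ester-bearing carbon, because the ester enolate is by far the best carbanion leaving group, so C1 keeps its configuration and now carries CHO and CH2CO2Et, after which aqueous acid hydrolyses the C5 dioxolane.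

Step 9
Reactants: 14 ethyl 2-[(1R)-1-formyl-2,6,6-trimethyl-5-oxocyclohex-2-en-1-yl]acetate; 2 ethylene glycol
Product: 15 ethyl 2-[(1R)-1-(1,3-dioxolan-2-yl)-2,6,6-trimethyl-5-oxocyclohex-2-en-1-yl]acetate
Conditions: 2 (1.05 equiv), PPTS (cat.), PhH, reflux, Dean–Stark
Reagents that add atoms: none
Why: Acetalisation under equilibrating conditions with one equivalent of diol: the dioxolane settles on the aldehyde, whose acetal is much more favourable than the ketal of the C5 ketone flanked by the gem-dimethyl carbon, so the aldehyde is masked for steps 10 to 13 while the ketone stays free.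

Step 10
Reactants: 15 ethyl 2-[(1R)-1-(1,3-dioxolan-2-yl)-2,6,6-trimethyl-5-oxocyclohex-2-en-1-yl]acetate
Product: 16 ethyl 2-[(1R)-1-(1,3-dioxolan-2-yl)-2,6,6-trimethyl-5-(trifluoromethanesulfonyloxy)cyclohexa-2,4-dien-1-yl]acetate
Conditions: KN(SiMe3)2, THF, −78 °C; PhNTf2, −78 → 0 °C
Reagents that add atoms: N-phenylbis(trifluoromethanesulfonimide), O=S(=O)(N(c1ccccc1)S(=O)(=O)C(F)(F)F)C(F)(F)F
Why: Enol triflate formation: the C5 ketone can enolise only toward C4 (C6 is quaternary), its allylic α-hydrogens are far more acidic than those of the ester, and the dienolate is sulfonylated on oxygen by PhNTf2 to give the 2,4-dienyl triflate.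

Step 11
Reactants: 16 dienyl triflate
Product: 17 ethyl 2-[(1R)-5-bromo-1-(1,3-dioxolan-2-yl)-2,6,6-trimethylcyclohexa-2,4-dien-1-yl]acetate
Conditions: Ni(cod)2 (10 mol %), LiBr, DMA/THF, rt
Reagents that add atoms: lithium bromide, [Li+].[Br-]
Why: Nickel-catalysed conversion of an enol triflate into an alkenyl bromide: zerovalent nickel inserts into the C–OTf bond, triflate is exchanged for bromide and reductive elimination forms the C5–Br bond, with C1 untouched.

Step 12
Reactants: 17 bromodiene ester
Product: 19 1-[(1R)-5-bromo-1-(1,3-dioxolan-2-yl)-2,6,6-trimethylcyclohexa-2,4-dien-1-yl]-3-methylbut-3-en-2-one, via Weinreb amide 18 (not isolated)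
Conditions: MeNH(OMe)·HCl, i-PrMgCl, THF, −20 °C; then isopropenylmagnesium bromide, −20 → 0 °C; cold aq. NH4Cl
Reagents that add atoms: isopropenylmagnesium bromide, C=C(C)[Mg]Br
Why: Weinreb ketone synthesis in one flask: the chloromagnesium amide of N,O-dimethylhydroxylamine turns the ester into amide 18, whose magnesium chelate takes up one equivalent of the alkenyl Grignard reagent and collapses to the isopropenyl ketone only on work-up, while the alkenyl bromide is inert to both Grignard reagents at this temperature.

Step 13
Reactants: 19 isopropenyl ketone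
Product: 20 (2R)-1-[(1R)-5-bromo-1-(1,3-dioxolan-2-yl)-2,6,6-trimethylcyclohexa-2,4-dien-1-yl]-3-methylbut-3-en-2-ol
Conditions: (S)-Me-CBS oxazaborolidine (20 mol %), catecholborane, PhMe, −78 °C
Reagents that add atoms: none
Why: Corey–Bakshi–Shibata reduction: the oxazaborolidine binds the ketone with the α-branched alkenyl group as the large and the CH2 group as the small substituent, so the (S)-catalyst should deliver hydride to the face that gives the (R)-carbinol, and any 19 of the wrong C1 configuration is turned into a separable diastereomer.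

Step 14
Reactants: 20 (R)-allylic alcohol
Product: 22 (3R,5R)-9-bromo-6,10,10-trimethyl-3-(prop-1-en-2-yl)-2-oxaspiro[4.5]deca-6,8-dien-1-ol (lactol, both anomers), via hydroxy aldehyde 21 (not isolated)
Conditions: 1 M HCl, THF, 0 °C → rt
Reagents that add atoms: water, O
Why: Acid-catalysed acetal hydrolysis frees aldehyde 21, which is trapped at once by the γ-hydroxyl as the five-membered lactol (ring–chain tautomerism), and the lactol cannot dehydrate because C1 bears no hydrogen.

Step 15
Reactants: 22 lactol bromodiene
Product: 23 target CNP0141320.1 (Cα R, C1 S, Cac S, C2 S, C3 S)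
Conditions: NBS (1.05 equiv), NaHCO3, MeCN, −30 → 0 °C, dark
Reagents that add atoms: N-bromosuccinimide, O=C1CCC(=O)N1Br
Why: Bromoetherification (halonium-induced 4-exo cyclisation of a homoallylic hydroxyl to an oxetane): the bromonium ion forms on the electron-rich trisubstituted C2=C3 bond on the face opposite to the acetal arm, and the lactol hydroxyl, held on the other face of C1, opens it at the tertiary carbon C2 with anti addition, which sets C2, C3 and the acetal carbon in one event, the unreactive anomer feeding the reactive one through 21.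

Compound list
1 | 2,2-dimethylcyclohexane-1,3-dione | CC1(C)C(=O)CCCC1=O | starting material
2 | ethylene glycol | OCCO | starting material
3 | 6,6-dimethyl-1,4-dioxaspiro[4.5]decan-7-one | CC1(C)C(=O)CCCC12OCCO2 | intermediate
4 | (±)-6,6,8-trimethyl-1,4-dioxaspiro[4.5]decan-7-one | CC1CCC2(OCCO2)C(C)(C)C1=O | intermediate
5 | trimethyl[(6,6,8-trimethyl-1,4-dioxaspiro[4.5]dec-7-en-7-yl)oxy]silane | CC1=C(O[Si](C)(C)C)C(C)(C)C2(OCCO2)CC1 | intermediate (not isolated)
6 | 6,6,8-trimethyl-1,4-dioxaspiro[4.5]dec-8-en-7-one | CC1=CCC2(OCCO2)C(C)(C)C1=O | intermediate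
7 | trimethylsulfonium iodide | C[S+](C)C.[I-] | starting material
8 | (±)-4,8,8-trimethyl-1-oxaspiro[2.5]oct-4-en-7-one 7-(ethylene ketal) | CC1=CCC2(OCCO2)C(C)(C)C13CO3 | intermediate
9 | (±)-6,6,8-trimethyl-1,4-dioxaspiro[4.5]dec-8-ene-7-carbaldehyde | CC1=CCC2(OCCO2)C(C)(C)C1C=O | intermediate
10 | (E)-tert-butyldimethyl[(6,6,8-trimethyl-1,4-dioxaspiro[4.5]dec-8-en-7-ylidene)methoxy]silane | CC1=CCC2(OCCO2)C(C)(C)/C1=C/O[Si](C)(C)C(C)(C)C | intermediate
11 | ethyl diazoacetate | CCOC(=O)C=[N+]=[N-] | starting material
12 | ethyl (1R,2R,3R)-2-(tert-butyldimethylsilyloxy)-4,8,8-trimethyl-7-oxospiro[2.5]oct-4-ene-1-carboxylate 7-(ethylene ketal) | CCOC(=O)[C@H]1[C@@H](O[Si](C)(C)C(C)(C)C)[C@@]12C(C)=CCC3(OCCO3)C2(C)C | intermediate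
13 | ethyl 2-[(7R)-7-formyl-6,6,8-trimethyl-1,4-dioxaspiro[4.5]dec-8-en-7-yl]acetate | CCOC(=O)C[C@@]1(C=O)C(C)=CCC2(OCCO2)C1(C)C | intermediate (not isolated)
14 | ethyl 2-[(1R)-1-formyl-2,6,6-trimethyl-5-oxocyclohex-2-en-1-yl]acetate | CCOC(=O)C[C@@]1(C=O)C(C)=CCC(=O)C1(C)C | intermediate
15 | ethyl 2-[(1R)-1-(1,3-dioxolan-2-yl)-2,6,6-trimethyl-5-oxocyclohex-2-en-1-yl]acetate | CCOC(=O)C[C@@]1(C2OCCO2)C(C)=CCC(=O)C1(C)C | intermediate
16 | ethyl 2-[(1R)-1-(1,3-dioxolan-2-yl)-2,6,6-trimethyl-5-(trifluoromethanesulfonyloxy)cyclohexa-2,4-dien-1-yl]acetate | CCOC(=O)C[C@@]1(C2OCCO2)C(C)=CC=C(OS(=O)(=O)C(F)(F)F)C1(C)C | intermediate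
17 | ethyl 2-[(1R)-5-bromo-1-(1,3-dioxolan-2-yl)-2,6,6-trimethylcyclohexa-2,4-dien-1-yl]acetate | CCOC(=O)C[C@@]1(C2OCCO2)C(C)=CC=C(Br)C1(C)C | intermediate
18 | 2-[(1R)-5-bromo-1-(1,3-dioxolan-2-yl)-2,6,6-trimethylcyclohexa-2,4-dien-1-yl]-N-methoxy-N-methylacetamide | CON(C)C(=O)C[C@@]1(C2OCCO2)C(C)=CC=C(Br)C1(C)C | intermediate (not isolated)
19 | 1-[(1R)-5-bromo-1-(1,3-dioxolan-2-yl)-2,6,6-trimethylcyclohexa-2,4-dien-1-yl]-3-methylbut-3-en-2-one | C=C(C)C(=O)C[C@@]1(C2OCCO2)C(C)=CC=C(Br)C1(C)C | intermediate
20 | (2R)-1-[(1R)-5-bromo-1-(1,3-dioxolan-2-yl)-2,6,6-trimethylcyclohexa-2,4-dien-1-yl]-3-methylbut-3-en-2-ol | C=C(C)[C@H](O)C[C@@]1(C2OCCO2)C(C)=CC=C(Br)C1(C)C | intermediate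
21 | (1R)-5-bromo-1-[(2R)-2-hydroxy-3-methylbut-3-en-1-yl]-2,6,6-trimethylcyclohexa-2,4-diene-1-carbaldehyde | C=C(C)[C@H](O)C[C@@]1(C=O)C(C)=CC=C(Br)C1(C)C | intermediate (not isolated)
22 | (3R,5R)-9-bromo-6,10,10-trimethyl-3-(prop-1-en-2-yl)-2-oxaspiro[4.5]deca-6,8-dien-1-ol (both anomers) | C=C(C)[C@H]1C[C@@]2(C(O)O1)C(C)=CC=C(Br)C2(C)C | intermediate
23 | CNP0141320.1: cyclohexene C1–C6 with 3,5-dibromo, 2,6,6-trimethyl substitution, oxetane O bridging C2 and Cac, tetrahydrofuran spiro at C1 bearing isopropenyl on Cα (Cα R, C1 S, Cac S, C2 S, C3 S) | C=C(C)[C@H]1C[C@@]23[C@@H](O1)O[C@]2(C)[C@@H](Br)C=C(Br)C3(C)C | target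

Total step count: 15 steps.
Longest linear sequence: 15 steps (1 → 23).

Steps most likely to fail

Step 7. The carbene may not tell the two faces apart well enough, or the ester may not keep to the C2 side, so that the spiro carbon is formed with low enantiomeric purity. The fallback gives up catalyst control and resolves. It sets out from 10: cyclopropanation with 11 under an achiral catalyst (Cu(acac)2 or Rh2(OAc)4) gives 12 together with the enantiomer of 12 F1. The conditions of step 8 convert the pair into 14 and the enantiomeric keto aldehyde ester F3, by way of the enantiomeric ketal oxo ester F2. Preparative chromatography on a chiral stationary phase then delivers 14, where the route is rejoined.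

Step 15. The four-membered closure may be outrun by five-membered closures, either attack of the carbinol oxygen of ring-opened 21 on C2 or attack of the lactol oxygen on the allylic carbon C3. The bromine electrophile may also be consumed by the isopropenyl group or by oxidation of the lactol. The fallback separates C–Br from C–O bond formation and reverses the polarity of the ring closure. It sets out from 19, which has no free hydroxyl and a ketone-deactivated side-chain alkene. NBS in aqueous acetone should give the trans bromohydrin enone F4, with the bromonium ion on the face away from the dioxolanyl arm and water entering at the tertiary C2. The reduction of step 13 gives the bromohydrin carbinol F5, and the hydrolysis of step 14 gives the lactol tertiary alcohol F6. Mitsunobu-type dehydration (PPh3, DIAD), in which the activated anomeric carbon is captured by the C2 hydroxyl held on the same face, closes the oxetane acetal and rejoins the route at 23.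

Step 4. The ylide may fail to add to the carbonyl carbon flanked by C2 and the gem-dimethyl carbon, through γ-deprotonation of the enone or simple lack of reaction. The fallback is a carbonylative one-carbon homologation that bypasses steps 3 to 5. It sets out from 4: KN(SiMe3)2 and PhNTf2 give the only possible enol triflate F7. Palladium-catalysed formylation (Pd(PPh3)4, CO, Bu3SnH, THF, 50 °C) gives the conjugated enal F8. γ-Deprotonation at the ring CH2 (C3) with O-silylation (TBSOTf, Et3N) then gives 10, where the route is rejoined.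

Further compounds
F1 | step 7 | enantiomer of 12 | CCOC(=O)[C@@H]1[C@H](O[Si](C)(C)C(C)(C)C)[C@]12C(C)=CCC3(OCCO3)C2(C)C
F2 | step 7 | ethyl 2-[(7S)-7-formyl-6,6,8-trimethyl-1,4-dioxaspiro[4.5]dec-8-en-7-yl]acetate | CCOC(=O)C[C@]1(C=O)C(C)=CCC2(OCCO2)C1(C)C
F3 | step 7 | ethyl 2-[(1S)-1-formyl-2,6,6-trimethyl-5-oxocyclohex-2-en-1-yl]acetate | CCOC(=O)C[C@]1(C=O)C(C)=CCC(=O)C1(C)C
F4 | step 15 | bromohydrin enone: 19 with OH on C2 (face of the dioxolanyl arm) and Br on C3 (opposite face), C4=C5(Br) retained | C=C(C)C(=O)C[C@@]1(C2OCCO2)[C@](C)(O)[C@@H](Br)C=C(Br)C1(C)C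
F5 | step 15 | bromohydrin carbinol: (R)-allylic alcohol from F4 | C=C(C)[C@H](O)C[C@@]1(C2OCCO2)[C@](C)(O)[C@@H](Br)C=C(Br)C1(C)C
F6 | step 15 | lactol tertiary alcohol: 22 carrying OH on C2 and Br on C3 | C=C(C)[C@H]1C[C@@]2(C(O)O1)[C@](C)(O)[C@@H](Br)C=C(Br)C2(C)C
F7 | step 4 | 6,6,8-trimethyl-1,4-dioxaspiro[4.5]dec-7-en-7-yl trifluoromethanesulfonate | CC1=C(OS(=O)(=O)C(F)(F)F)C(C)(C)C2(OCCO2)CC1
F8 | step 4 | 6,6,8-trimethyl-1,4-dioxaspiro[4.5]dec-7-ene-7-carbaldehyde | CC1=C(C=O)C(C)(C)C2(OCCO2)CC1
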